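The ten-membered carbocycle is cut at C2–C3 (germacrane numbering). One palladium-catalysed allylic alkylation joins the sulfone-stabilised C2 carbanion, flanked by the C1 ketone, to the primary terminus C3 of the C3–C4–C5 allyl unit attached to C6 of the butenolide ring (O, C6, C7, C11, C12). It closes the ring and keeps the (4E)-alkene that later becomes the epoxide. The precursor is an open-chain butenolide: C6 carries the (E)-allylic methyl carbonate, C7 the citramalate-derived C8–C10/C1 chain ending in the β-keto sulfone, with C8–OTBS, a free tertiary C10–OH and C13–OPMB.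

Key step: step 17

Numbering: C1 ketone, C2 and C3 methylenes, C4=C5 (later the epoxide), C6 lactone O–CH, C7=C11 butenolide alkene, C8 carbinol, C9 CH2, C10 quaternary carbinol, C12 lactone C=O, C13 CH2O.
Assumption: 4-methoxybenzyl chloromethyl ether is taken as an available reagent (one step from 4-methoxybenzyl alcohol); the γ-hydroxy ketones 6 and 21, which can close to cyclic hemiketals, are drawn open-chain.

Step 1
Reactants: 1 (R)-citramalic acid
Product: 2 2-[(4R)-2,2,4-trimethyl-5-oxo-1,3-dioxolan-4-yl]acetic acid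
Conditions: 2,2-dimethoxypropane, TsOH (cat.), CH2Cl2, rt
Reagents that add atoms: 2,2-dimethoxypropane COC(C)(C)OC
Why: Acid-catalysed acetalisation ties the α-hydroxy acid into a five-membered dioxolanone and leaves the CH2CO2H group free, without touching the C10 stereocentre.

Step 2
Reactants: 2 2-[(4R)-2,2,4-trimethyl-5-oxo-1,3-dioxolan-4-yl]acetic acid
Product: 4 (3R)-3-hydroxy-3-methyloxolan-2-one, via hydroxyethyl dioxolanone 3 (not isolated)
Conditions: BH3·SMe2, THF, 0 °C to rt; MeOH; then TsOH (cat.), CH2Cl2, rt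
Reagents that add atoms: none
Why: Chemoselective borane reduction of the free carboxylic acid beside the dioxolanone, followed by acid-catalysed translactonisation that expels acetone and gives the γ-lactone.

Step 3
Reactants: 4 (3R)-3-hydroxy-3-methyloxolan-2-one; 5 methyl phenyl sulfone
Product: 6 (3R)-3,5-dihydroxy-3-methyl-1-(phenylsulfonyl)pentan-2-one
Conditions: 5 (3.5 equiv), n-BuLi, THF, -78 °C; then 4, -78 to 0 °C; H2O
Reagents that add atoms: none
Why: Claisen-type acylation of the sulfonyl carbanion by the lactone (one equivalent each for the alkoxide, the addition and the product enolate) should stop at the ketone because the product is held as its enolate, and C10 has no proton to lose.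

Step 4
Reactants: 6 (3R)-3,5-dihydroxy-3-methyl-1-(phenylsulfonyl)pentan-2-one
Product: 7 (3R)-3-hydroxy-3-methyl-4-oxo-5-(phenylsulfonyl)pentanal
Conditions: Dess–Martin periodinane, CH2Cl2, 0 °C to rt; used at once
Reagents that add atoms: none
Why: Dess–Martin oxidation of the primary alcohol runs without base, so the tertiary alcohol and the acidic keto sulfone should survive.

Step 5
Reactants: 8 prenyl acetate
Product: 9 (2E)-4-hydroxy-3-methylbut-2-en-1-yl acetate
Conditions: SeO2 (cat.), t-BuOOH, CH2Cl2, rt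
Reagents that add atoms: tert-butyl hydroperoxide CC(C)(C)OO
Why: SeO2/t-BuOOH allylic oxidation (ene reaction, then [2,3]-shift) hydroxylates the (E)-methyl group selectively and so fixes the E geometry of the future C4=C5 bond.

Step 6
Reactants: 9 (2E)-4-hydroxy-3-methylbut-2-en-1-yl acetate
Product: 10 (2E)-4-[(tert-butyldimethylsilyl)oxy]-3-methylbut-2-en-1-yl acetate
Conditions: TBSCl, imidazole, DMF, rt
Reagents that add atoms: tert-butyldimethylsilyl chloride CC(C)(C)[Si](C)(C)Cl
Why: Standard silylation of the primary allylic alcohol (the future C3–OH).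

Step 7
Reactants: 10 (2E)-4-[(tert-butyldimethylsilyl)oxy]-3-methylbut-2-en-1-yl acetate
Product: 11 (2E)-4-[(tert-butyldimethylsilyl)oxy]-3-methylbut-2-en-1-ol
Conditions: K2CO3 (cat.), MeOH, 0 °C
Reagents that add atoms: none
Why: Base-catalysed methanolysis (transesterification) removes the acetate and leaves the silyl ether.

Step 8
Reactants: 11 (2E)-4-[(tert-butyldimethylsilyl)oxy]-3-methylbut-2-en-1-ol
Product: 12 (2E)-4-[(tert-butyldimethylsilyl)oxy]-3-methylbut-2-enal
Conditions: MnO2, CH2Cl2, rt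
Reagents that add atoms: none
Why: MnO2 oxidation of the allylic alcohol should give the enal (the C6 electrophile) without E/Z isomerisation.

Step 9
Reactants: 12 (2E)-4-[(tert-butyldimethylsilyl)oxy]-3-methylbut-2-enal; 13 methyl propiolate
Product: 14 methyl (4R,5E)-7-[(tert-butyldimethylsilyl)oxy]-4-hydroxy-6-methylhept-5-en-2-ynoate
Conditions: 13, Me2Zn, ProPhenol (Si-face-selective enantiomer, cat.), Ph3PO (cat.), toluene, 4 °C; H2O
Reagents that add atoms: none
Why: Zinc–ProPhenol catalysed asymmetric alkynylation of the enal adds the zinc acetylide to the Si face and sets C6 (R) by catalyst control.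

Step 10
Reactants: 14 methyl (4R,5E)-7-[(tert-butyldimethylsilyl)oxy]-4-hydroxy-6-methylhept-5-en-2-ynoate
Product: 15 methyl (4R,5E)-4,7-bis[(tert-butyldimethylsilyl)oxy]-6-methylhept-5-en-2-ynoate
Conditions: TBSOTf, 2,6-lutidine, CH2Cl2, -78 °C
Reagents that add atoms: tert-butyldimethylsilyl triflate CC(C)(C)[Si](C)(C)OS(=O)(=O)C(F)(F)F
Why: Silyl triflate silylation masks the C6 hydroxyl for the cuprate step.

Step 11
Reactants: 15 methyl (4R,5E)-4,7-bis[(tert-butyldimethylsilyl)oxy]-6-methylhept-5-en-2-ynoate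
Product: 17 methyl (2E,4R,5E)-4,7-bis[(tert-butyldimethylsilyl)oxy]-2-{[(4-methoxybenzyl)oxy]methyl}-6-methyl-3-(tributylstannyl)hepta-2,5-dienoate, via alkenylcopper adduct 16 (not isolated)
Conditions: Bu3SnH, LiN(i-Pr)2, THF, -78 °C; CuBr·SMe2; 15, -78 °C; then 4-methoxybenzyl chloromethyl ether, DMPU, -78 °C
Reagents that add atoms: tributyltin hydride CCCC[SnH](CCCC)CCCC; 4-methoxybenzyl chloromethyl ether COc1ccc(COCCl)cc1
Why: Syn stannylcupration of the ynoate puts tin on the β-carbon C7 and copper on C11, and alkylation of the alkenylcopper at -78 °C with retention (conjugate addition–alkylation) should place CH2OPMB cis to tin and C6 cis to the ester.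

Step 12
Reactants: 17 methyl (2E,4R,5E)-4,7-bis[(tert-butyldimethylsilyl)oxy]-2-{[(4-methoxybenzyl)oxy]methyl}-6-methyl-3-(tributylstannyl)hepta-2,5-dienoate
Product: 18 methyl (2E,4R,5E)-4,7-bis[(tert-butyldimethylsilyl)oxy]-3-iodo-2-{[(4-methoxybenzyl)oxy]methyl}-6-methylhepta-2,5-dienoate
Conditions: I2, CH2Cl2, 0 °C
Reagents that add atoms: iodine II
Why: Iododestannylation replaces tin by iodine with retention of the alkene geometry.

Step 13
Reactants: 18 methyl (2E,4R,5E)-4,7-bis[(tert-butyldimethylsilyl)oxy]-3-iodo-2-{[(4-methoxybenzyl)oxy]methyl}-6-methylhepta-2,5-dienoate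
Product: 20 (5R)-5-[(1E)-3-hydroxy-2-methylprop-1-en-1-yl]-4-iodo-3-{[(4-methoxybenzyl)oxy]methyl}furan-2(5H)-one, via dihydroxy iodo ester 19 (not isolated)
Conditions: aq. HF, MeCN, 0 °C to rt
Reagents that add atoms: none
Why: Desilylation frees the C6 hydroxyl, which lactonises onto the cis ester to form the butenolide; no bond to C6 is broken, so its configuration is kept.

Step 14
Reactants: 20 (5R)-5-[(1E)-3-hydroxy-2-methylprop-1-en-1-yl]-4-iodo-3-{[(4-methoxybenzyl)oxy]methyl}furan-2(5H)-one; 7 (3R)-3-hydroxy-3-methyl-4-oxo-5-(phenylsulfonyl)pentanal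
Product: 21 (5R)-4-[(1S,3R)-1,3-dihydroxy-3-methyl-4-oxo-5-(phenylsulfonyl)pentyl]-5-[(1E)-3-hydroxy-2-methylprop-1-en-1-yl]-3-{[(4-methoxybenzyl)oxy]methyl}furan-2(5H)-one
Conditions: CrCl2, NiCl2 (cat.), N-[2-(4-isopropyl-4,5-dihydro-1,3-oxazol-2-yl)-6-methylphenyl]methanesulfonamide (Re-face-selective enantiomer), Et3N, THF, rt
Reagents that add atoms: none
Why: Nozaki–Hiyama–Kishi coupling (nickel activation of the alkenyl iodide, transfer to trivalent chromium) adds C7 to the aldehyde only, tolerating the ketone, lactone and free hydroxyls, and the chiral sulfonamide–chromium complex should direct attack to the Re face and set C8 (S).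

Step 15
Reactants: 21 (5R)-4-[(1S,3R)-1,3-dihydroxy-3-methyl-4-oxo-5-(phenylsulfonyl)pentyl]-5-[(1E)-3-hydroxy-2-methylprop-1-en-1-yl]-3-{[(4-methoxybenzyl)oxy]methyl}furan-2(5H)-one
Product: 22 (2E)-3-[(2R)-3-[(1S,3R)-1,3-dihydroxy-3-methyl-4-oxo-5-(phenylsulfonyl)pentyl]-4-{[(4-methoxybenzyl)oxy]methyl}-5-oxo-2,5-dihydrofuran-2-yl]-2-methylprop-2-en-1-yl methyl carbonate
Conditions: ClCO2Me, pyridine, CH2Cl2, -20 °C
Reagents that add atoms: methyl chloroformate COC(=O)Cl
Why: Chemoselective acylation of the unhindered primary allylic C3 hydroxyl over the hindered secondary C8 and tertiary C10 hydroxyls installs the leaving group.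

Step 16
Reactants: 22 (2E)-3-[(2R)-3-[(1S,3R)-1,3-dihydroxy-3-methyl-4-oxo-5-(phenylsulfonyl)pentyl]-4-{[(4-methoxybenzyl)oxy]methyl}-5-oxo-2,5-dihydrofuran-2-yl]-2-methylprop-2-en-1-yl methyl carbonate
Product: 23 (2E)-3-[(2R)-3-[(1S,3R)-1-[(tert-butyldimethylsilyl)oxy]-3-hydroxy-3-methyl-4-oxo-5-(phenylsulfonyl)pentyl]-4-{[(4-methoxybenzyl)oxy]methyl}-5-oxo-2,5-dihydrofuran-2-yl]-2-methylprop-2-en-1-yl methyl carbonate
Conditions: TBSCl, imidazole, DMAP (cat.), DMF, 35 °C
Reagents that add atoms: tert-butyldimethylsilyl chloride CC(C)(C)[Si](C)(C)Cl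
Why: Silylation of the secondary C8 hydroxyl, while the tertiary α-keto C10 hydroxyl is inert to TBSCl and stays free.

Step 17
Reactants: 23 (2E)-3-[(2R)-3-[(1S,3R)-1-[(tert-butyldimethylsilyl)oxy]-3-hydroxy-3-methyl-4-oxo-5-(phenylsulfonyl)pentyl]-4-{[(4-methoxybenzyl)oxy]methyl}-5-oxo-2,5-dihydrofuran-2-yl]-2-methylprop-2-en-1-yl methyl carbonate
Product: 24 (4E,6R,8S,10R)-8-[(tert-butyldimethylsilyl)oxy]-10-hydroxy-13-[(4-methoxybenzyl)oxy]-1-oxo-2-(phenylsulfonyl)germacra-4,7(11)-dien-12,6-olide (C2 drawn S)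
Conditions: Pd(PPh3)4 (zerovalent palladium, 10 mol %), THF, 40 °C, slow addition to 0.002 M
Reagents that add atoms: none
Why: Zerovalent palladium ionises the primary allylic carbonate, CO2 is lost and the methoxide formed deprotonates the keto sulfone, whose soft carbanion attacks the syn π-allyl complex anti to palladium. The closest known reaction is the palladium-catalysed macrocyclisation of stabilised carbanions onto allylic carbonates under neutral conditions (Tsuji–Trost type), established for ten-membered and larger carbocycles. The ten-membered ring closes by attack of C2 on the remote primary allyl terminus C3, which leaves C4=C5 inside the ring; attack at C5 would give an eight-membered ring with an exocyclic isopropenyl group. C2 is the only new stereocentre, is not controlled beyond the ring conformation during attack, and is erased in step 18. The step needs C3 over C5 attack, retention of the E geometry, C- over O-alkylation and ionisation of the carbonate rather than of the allylic lactone at C6; these should be secured by the unhindered terminus remote from the C6 oxygen, the syn allyl geometry inherited from the (E)-carbonate, the soft sulfonyl enolate and the much higher reactivity of a primary carbonate at 40 °C, with slow addition at high dilution suppressing oligomers. The free tertiary C10 hydroxyl and the PMB ether (not an ester) at allylic C13 avoid acyl transfer to the carbanion and a second ionisable allylic ester.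

Step 18
Reactants: 24 (4E,6R,8S,10R)-8-[(tert-butyldimethylsilyl)oxy]-10-hydroxy-13-[(4-methoxybenzyl)oxy]-1-oxo-2-(phenylsulfonyl)germacra-4,7(11)-dien-12,6-olide
Product: 25 (4E,6R,8S,10R)-8-[(tert-butyldimethylsilyl)oxy]-10-hydroxy-13-[(4-methoxybenzyl)oxy]-1-oxogermacra-4,7(11)-dien-12,6-olide
Conditions: Al(Hg), THF–H2O, 0 °C to rt
Reagents that add atoms: none
Why: Reductive desulfonylation of the β-keto sulfone by electron transfer from aluminium amalgam removes the sulfone and the transient C2 stereocentre.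

Step 19
Reactants: 25 (4E,6R,8S,10R)-8-[(tert-butyldimethylsilyl)oxy]-10-hydroxy-13-[(4-methoxybenzyl)oxy]-1-oxogermacra-4,7(11)-dien-12,6-olide
Product: 26 (4E,6R,8S,10R)-8-[(tert-butyldimethylsilyl)oxy]-10,13-dihydroxy-1-oxogermacra-4,7(11)-dien-12,6-olide
Conditions: DDQ, CH2Cl2–pH 7 buffer, 0 °C
Reagents that add atoms: none
Why: Oxidative PMB cleavage by DDQ (benzylic hydride abstraction, then hydrolysis) frees C13–OH and leaves the silyl ether and alkenes alone.

Step 20
Reactants: 26 (4E,6R,8S,10R)-8-[(tert-butyldimethylsilyl)oxy]-10,13-dihydroxy-1-oxogermacra-4,7(11)-dien-12,6-olide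
Product: 27 (4E,6R,8S,10R)-10,13-diacetoxy-8-[(tert-butyldimethylsilyl)oxy]-1-oxogermacra-4,7(11)-dien-12,6-olide
Conditions: Ac2O, DMAP, Et3N, CH2Cl2, rt
Reagents that add atoms: acetic anhydride CC(=O)OC(C)=O
Why: DMAP-catalysed acylation acetylates the primary C13 hydroxyl quickly and the tertiary α-keto C10 hydroxyl more slowly, without touching C10 itself.

Step 21
Reactants: 27 (4E,6R,8S,10R)-10,13-diacetoxy-8-[(tert-butyldimethylsilyl)oxy]-1-oxogermacra-4,7(11)-dien-12,6-olide
Product: 28 (4E,6R,8S,10R)-10,13-diacetoxy-8-hydroxy-1-oxogermacra-4,7(11)-dien-12,6-olide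
Conditions: HF·pyridine, THF, 0 °C to rt
Reagents that add atoms: none
Why: Acidic fluoride desilylation frees C8–OH without the basic conditions that would endanger the acetates and the C6 proton.

Step 22
Reactants: 28 (4E,6R,8S,10R)-10,13-diacetoxy-8-hydroxy-1-oxogermacra-4,7(11)-dien-12,6-olide; 29 angelic acid
Product: 30 (4E,6R,8S,10R)-10,13-diacetoxy-8-[(Z)-2-methylbut-2-enoyloxy]-1-oxogermacra-4,7(11)-dien-12,6-olide
Conditions: 29, 2,4,6-trichlorobenzoyl chloride, Et3N, toluene, rt; then 28, 75 °C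
Reagents that add atoms: none
Why: Yamaguchi-type esterification through the mixed anhydride, run without a nucleophilic catalyst, should acylate C8–OH with retention at C8 and keep the Z geometry of the angelate.

Step 23
Reactants: 30 (4E,6R,8S,10R)-10,13-diacetoxy-8-[(Z)-2-methylbut-2-enoyloxy]-1-oxogermacra-4,7(11)-dien-12,6-olide
Product: 31 (4R,5R,6S,8S,10R)-10,13-diacetoxy-8-[(Z)-2-methylbut-2-enoyloxy]-4,5-epoxy-1-oxogermacr-7(11)-en-12,6-olide (target)
Conditions: mCPBA, CH2Cl2, 0 °C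
Reagents that add atoms: 3-chloroperbenzoic acid OOC(=O)c1cccc(Cl)c1
Why: Prilezhaev epoxidation picks the electron-rich ring alkene over the two conjugated ones; with H6 in the alkene plane (allylic 1,3-strain against the C4 methyl) the ring chain through C7 covers one face, so the peracid should add to the outer face, syn to the lactone oxygen, giving 4R,5R.

Compound list
1 | (R)-citramalic acid | OC(=O)C[C@@](C)(O)C(=O)O | starting material
2 | 2-[(4R)-2,2,4-trimethyl-5-oxo-1,3-dioxolan-4-yl]acetic acid | OC(=O)C[C@@]1(C)OC(C)(C)OC1=O | intermediate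
3 | (5R)-5-(2-hydroxyethyl)-2,2,5-trimethyl-1,3-dioxolan-4-one (not isolated) | OCC[C@@]1(C)OC(C)(C)OC1=O | intermediate
4 | (3R)-3-hydroxy-3-methyloxolan-2-one | O=C1OCC[C@@]1(C)O | intermediate
5 | methyl phenyl sulfone | CS(=O)(=O)c1ccccc1 | starting material
6 | (3R)-3,5-dihydroxy-3-methyl-1-(phenylsulfonyl)pentan-2-one | OCC[C@@](C)(O)C(=O)CS(=O)(=O)c1ccccc1 | intermediate
7 | (3R)-3-hydroxy-3-methyl-4-oxo-5-(phenylsulfonyl)pentanal | O=CC[C@@](C)(O)C(=O)CS(=O)(=O)c1ccccc1 | intermediate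
8 | prenyl acetate | CC(C)=CCOC(C)=O | starting material
9 | (2E)-4-hydroxy-3-methylbut-2-en-1-yl acetate | CC(=O)OC/C=C(\C)CO | intermediate
10 | (2E)-4-[(tert-butyldimethylsilyl)oxy]-3-methylbut-2-en-1-yl acetate | CC(=O)OC/C=C(\C)CO[Si](C)(C)C(C)(C)C | intermediate
11 | (2E)-4-[(tert-butyldimethylsilyl)oxy]-3-methylbut-2-en-1-ol | OC/C=C(\C)CO[Si](C)(C)C(C)(C)C | intermediate
12 | (2E)-4-[(tert-butyldimethylsilyl)oxy]-3-methylbut-2-enal | O=C/C=C(\C)CO[Si](C)(C)C(C)(C)C | intermediate
13 | methyl propiolate | C#CC(=O)OC | starting material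
14 | methyl (4R,5E)-7-[(tert-butyldimethylsilyl)oxy]-4-hydroxy-6-methylhept-5-en-2-ynoate | COC(=O)C#C[C@H](O)/C=C(\C)CO[Si](C)(C)C(C)(C)C | intermediate
15 | methyl (4R,5E)-4,7-bis[(tert-butyldimethylsilyl)oxy]-6-methylhept-5-en-2-ynoate | COC(=O)C#C[C@H](O[Si](C)(C)C(C)(C)C)/C=C(\C)CO[Si](C)(C)C(C)(C)C | intermediate
16 | methyl (2Z,4R,5E)-4,7-bis[(tert-butyldimethylsilyl)oxy]-2-cuprio-6-methyl-3-(tributylstannyl)hepta-2,5-dienoate (alkenylcopper adduct, not isolated) | COC(=O)/C([Cu])=C(/[Sn](CCCC)(CCCC)CCCC)[C@H](O[Si](C)(C)C(C)(C)C)/C=C(\C)CO[Si](C)(C)C(C)(C)C | intermediate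
17 | methyl (2E,4R,5E)-4,7-bis[(tert-butyldimethylsilyl)oxy]-2-{[(4-methoxybenzyl)oxy]methyl}-6-methyl-3-(tributylstannyl)hepta-2,5-dienoate | COC(=O)/C(COCc1ccc(OC)cc1)=C(/[Sn](CCCC)(CCCC)CCCC)[C@H](O[Si](C)(C)C(C)(C)C)/C=C(\C)CO[Si](C)(C)C(C)(C)C | intermediate
18 | methyl (2E,4R,5E)-4,7-bis[(tert-butyldimethylsilyl)oxy]-3-iodo-2-{[(4-methoxybenzyl)oxy]methyl}-6-methylhepta-2,5-dienoate | COC(=O)/C(COCc1ccc(OC)cc1)=C(/I)[C@H](O[Si](C)(C)C(C)(C)C)/C=C(\C)CO[Si](C)(C)C(C)(C)C | intermediate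
19 | methyl (2E,4R,5E)-4,7-dihydroxy-3-iodo-2-{[(4-methoxybenzyl)oxy]methyl}-6-methylhepta-2,5-dienoate (not isolated) | COC(=O)/C(COCc1ccc(OC)cc1)=C(/I)[C@H](O)/C=C(\C)CO | intermediate
20 | (5R)-5-[(1E)-3-hydroxy-2-methylprop-1-en-1-yl]-4-iodo-3-{[(4-methoxybenzyl)oxy]methyl}furan-2(5H)-one | O=C1O[C@H](/C=C(\C)CO)C(I)=C1COCc1ccc(OC)cc1 | intermediate
21 | (5R)-4-[(1S,3R)-1,3-dihydroxy-3-methyl-4-oxo-5-(phenylsulfonyl)pentyl]-5-[(1E)-3-hydroxy-2-methylprop-1-en-1-yl]-3-{[(4-methoxybenzyl)oxy]methyl}furan-2(5H)-one | O[C@@H](C[C@@](C)(O)C(=O)CS(=O)(=O)c1ccccc1)C1=C(COCc2ccc(OC)cc2)C(=O)O[C@@H]1/C=C(\C)CO | intermediate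
22 | C3 methyl carbonate of 21 (C8–OH and C10–OH free; 6R,8S,10R) | O[C@@H](C[C@@](C)(O)C(=O)CS(=O)(=O)c1ccccc1)C1=C(COCc2ccc(OC)cc2)C(=O)O[C@@H]1/C=C(\C)COC(=O)OC | intermediate
23 | cyclisation precursor: C8 TBS ether of 22 (C10–OH free; 6R,8S,10R) | CC(C)(C)[Si](C)(C)O[C@@H](C[C@@](C)(O)C(=O)CS(=O)(=O)c1ccccc1)C1=C(COCc2ccc(OC)cc2)C(=O)O[C@@H]1/C=C(\C)COC(=O)OC | intermediate
24 | (4E,6R,8S,10R)-8-[(tert-butyldimethylsilyl)oxy]-10-hydroxy-13-[(4-methoxybenzyl)oxy]-1-oxo-2-(phenylsulfonyl)germacra-4,7(11)-dien-12,6-olide (C2 drawn S; either epimer serves) | CC(C)(C)[Si](C)(C)O[C@H]1C[C@@](C)(O)C(=O)[C@@H](S(=O)(=O)c3ccccc3)C/C(C)=C/[C@H]2OC(=O)C(COCc3ccc(OC)cc3)=C12 | intermediate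
25 | (4E,6R,8S,10R)-8-[(tert-butyldimethylsilyl)oxy]-10-hydroxy-13-[(4-methoxybenzyl)oxy]-1-oxogermacra-4,7(11)-dien-12,6-olide | CC(C)(C)[Si](C)(C)O[C@H]1C[C@@](C)(O)C(=O)CC/C(C)=C/[C@H]2OC(=O)C(COCc3ccc(OC)cc3)=C12 | intermediate
26 | (4E,6R,8S,10R)-8-[(tert-butyldimethylsilyl)oxy]-10,13-dihydroxy-1-oxogermacra-4,7(11)-dien-12,6-olide | CC(C)(C)[Si](C)(C)O[C@H]1C[C@@](C)(O)C(=O)CC/C(C)=C/[C@H]2OC(=O)C(CO)=C12 | intermediate
27 | (4E,6R,8S,10R)-10,13-diacetoxy-8-[(tert-butyldimethylsilyl)oxy]-1-oxogermacra-4,7(11)-dien-12,6-olide | CC(C)(C)[Si](C)(C)O[C@H]1C[C@@](C)(OC(C)=O)C(=O)CC/C(C)=C/[C@H]2OC(=O)C(COC(C)=O)=C12 | intermediate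
28 | (4E,6R,8S,10R)-10,13-diacetoxy-8-hydroxy-1-oxogermacra-4,7(11)-dien-12,6-olide | O[C@H]1C[C@@](C)(OC(C)=O)C(=O)CC/C(C)=C/[C@H]2OC(=O)C(COC(C)=O)=C12 | intermediate
29 | angelic acid, (Z)-2-methylbut-2-enoic acid | C/C=C(/C)C(=O)O | starting material
30 | (4E,6R,8S,10R)-10,13-diacetoxy-8-[(Z)-2-methylbut-2-enoyloxy]-1-oxogermacra-4,7(11)-dien-12,6-olide | C/C=C(/C)C(=O)O[C@H]1C[C@@](C)(OC(C)=O)C(=O)CC/C(C)=C/[C@H]2OC(=O)C(COC(C)=O)=C12 | intermediate
31 | (4R,5R,6S,8S,10R)-10,13-diacetoxy-8-[(Z)-2-methylbut-2-enoyloxy]-4,5-epoxy-1-oxogermacr-7(11)-en-12,6-olide | C/C=C(/C)C(=O)O[C@H]1C[C@@](C)(OC(C)=O)C(=O)CC[C@@]2(C)O[C@@H]2[C@H]2OC(=O)C(COC(C)=O)=C12 | target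

Total step count: 23. Longest linear sequence: 19 steps (steps 5 to 23, from prenyl acetate).

Steps most likely to fail

Step 17. Oligomerisation may outrun ring closure, the carbanion may attack the inner terminus C5, or palladium may also ionise the allylic lactone C6–O, which would scramble C6 or lead to a diene by elimination. The fallback is a palladium-free intramolecular SN2 alkylation of the keto sulfone carbanion. It sets out from 21: Appel bromination of the primary allylic alcohol (CBr4, PPh3, CH2Cl2, -20 °C) should give (5R)-5-[(1E)-3-bromo-2-methylprop-1-en-1-yl]-4-[(1S,3R)-1,3-dihydroxy-3-methyl-4-oxo-5-(phenylsulfonyl)pentyl]-3-{[(4-methoxybenzyl)oxy]methyl}furan-2(5H)-one F1. Silylation of C8–OH (TBSCl, imidazole, DMF) should then give its C8 tert-butyldimethylsilyl ether F2. Slow addition of F2 to Cs2CO3 in MeCN at high dilution should form the C2–C3 bond by displacement of the primary allylic bromide and come back to the route at 24.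

Step 11. The alkenylcopper may equilibrate through its allenoate form before it is alkylated, so that the alkene geometry is lost, or the alkylation may be too slow at -78 °C. The fallback captures the copper intermediate as an aldol and forms the ether separately. It sets out from 15: the same stannylcuprate adduct is trapped at -78 °C with monomeric formaldehyde, a faster electrophile, to give methyl (2E,4R,5E)-4,7-bis[(tert-butyldimethylsilyl)oxy]-2-(hydroxymethyl)-6-methyl-3-(tributylstannyl)hepta-2,5-dienoate F3. Etherification with 4-methoxybenzyl trichloroacetimidate and La(OTf)3 (cat.) in toluene comes back to the route at 17.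

Step 14. Aldehyde 7 may close on itself by aldol addition of its acidic C2 methylene to C8 faster than the chromium reagent adds, and weak facial control at C8 would compound the loss. The fallback carries C2 at the sulfide oxidation level, which removes the acidity. It sets out from 4:
- (phenylthio)methyllithium (thioanisole, n-BuLi, DABCO, THF) should open the lactone to (3R)-3,5-dihydroxy-3-methyl-1-(phenylthio)pentan-2-one F4;
- Dess–Martin oxidation should give (3R)-3-hydroxy-3-methyl-4-oxo-5-(phenylthio)pentanal F5;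
- the same chromium coupling with 20 should give the phenylthio analogue of 21 F6;
- ClCO2Me and pyridine should give the phenylthio analogue of 22 F7;
- TBSCl and imidazole should give the phenylthio analogue of 23 F8;
- oxidation of the sulfide with H2O2 and (NH4)6Mo7O24 (cat.) in EtOH, which should spare the trisubstituted alkene, comes back to the route at 23.

Further compounds
F1 | step 17 | (5R)-5-[(1E)-3-bromo-2-methylprop-1-en-1-yl]-4-[(1S,3R)-1,3-dihydroxy-3-methyl-4-oxo-5-(phenylsulfonyl)pentyl]-3-{[(4-methoxybenzyl)oxy]methyl}furan-2(5H)-one | O[C@@H](C[C@@](C)(O)C(=O)CS(=O)(=O)c1ccccc1)C1=C(COCc2ccc(OC)cc2)C(=O)O[C@@H]1/C=C(\C)CBr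
F2 | step 17 | C8 tert-butyldimethylsilyl ether of F1 | CC(C)(C)[Si](C)(C)O[C@@H](C[C@@](C)(O)C(=O)CS(=O)(=O)c1ccccc1)C1=C(COCc2ccc(OC)cc2)C(=O)O[C@@H]1/C=C(\C)CBr
F3 | step 11 | methyl (2E,4R,5E)-4,7-bis[(tert-butyldimethylsilyl)oxy]-2-(hydroxymethyl)-6-methyl-3-(tributylstannyl)hepta-2,5-dienoate | COC(=O)/C(CO)=C(/[Sn](CCCC)(CCCC)CCCC)[C@H](O[Si](C)(C)C(C)(C)C)/C=C(\C)CO[Si](C)(C)C(C)(C)C
F4 | step 14 | (3R)-3,5-dihydroxy-3-methyl-1-(phenylthio)pentan-2-one | OCC[C@@](C)(O)C(=O)CSc1ccccc1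
F5 | step 14 | (3R)-3-hydroxy-3-methyl-4-oxo-5-(phenylthio)pentanal | O=CC[C@@](C)(O)C(=O)CSc1ccccc1
F6 | step 14 | (5R)-4-[(1S,3R)-1,3-dihydroxy-3-methyl-4-oxo-5-(phenylthio)pentyl]-5-[(1E)-3-hydroxy-2-methylprop-1-en-1-yl]-3-{[(4-methoxybenzyl)oxy]methyl}furan-2(5H)-one | O[C@@H](C[C@@](C)(O)C(=O)CSc1ccccc1)C1=C(COCc2ccc(OC)cc2)C(=O)O[C@@H]1/C=C(\C)CO
F7 | step 14 | C3 methyl carbonate of F6 | O[C@@H](C[C@@](C)(O)C(=O)CSc1ccccc1)C1=C(COCc2ccc(OC)cc2)C(=O)O[C@@H]1/C=C(\C)COC(=O)OC
F8 | step 14 | C8 tert-butyldimethylsilyl ether of F7 | CC(C)(C)[Si](C)(C)O[C@@H](C[C@@](C)(O)C(=O)CSc1ccccc1)C1=C(COCc2ccc(OC)cc2)C(=O)O[C@@H]1/C=C(\C)COC(=O)OC
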